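**Assumption:** positions are given in germacrane numbering (C1–C15). The catalyst antipode named in step 4 is the one expected to give the drawn configuration; if the observed sense is opposite, (S)-BINOL is used. The sense of induction in step 2 is to be established on the first run.

## Retrosynthetic overview

1. C4=C5: ring-closing metathesis of the vinyl lactone / isopropenyl ketone seco-triene **17** closes the ten-membered ring last.
2. C8–O: Mitsunobu esterification with tiglic acid, which inverts the C8 carbinol delivered by the fragment coupling.
3. C7–C8: indium Barbier union of bromomethyl butenolide **5** (carries C6) with β-hydroxy aldehyde **14** (carries C10).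
4. **5** comes from achiral triene acid **3** by catalytic asymmetric bromolactonisation (key step); **14** comes from 4-oxopentenoic acid by chiral-diol-catalysed asymmetric allylboration.
5. Ring order: γ-lactone (step 2), then cyclodecadienone (step 9).

## Route

**Step 1**
Reactants: **1** sorbic acid; **2** Eschenmoser's salt (N,N-dimethylmethyleneiminium iodide)
Product: **3** (3E)-2-methylidenehexa-3,5-dienoic acid (achiral)
Conditions: LDA (2.2 equiv), THF, −78 → −20 °C; **2**, −78 °C → rt; then MeI, MeOH, rt; then aq. NaHCO3 (one pot). Keep **3** cold in solution with BHT and use the same day.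
Reagents that add atoms: Eschenmoser's salt, C=[N+](C)C.[I-] (supplies the CH2)
Why: Eschenmoser α-methylenation: the sorbate dienediolate reacts at Cα (deconjugative Mannich) and quaternisation/E1cB loss of NMe3 in the same flask gives the achiral cross-conjugated triene acid, the Mannich base not being isolated.

**Step 2 (key step)**
Reactants: **3**; **4** N-bromosuccinimide
Product: **5** (5R)-3-(bromomethyl)-5-ethenylfuran-2(5H)-one
Conditions: NBS (1.1 equiv), O-(9-quininyl) or O-(9-quinidinyl) N-(4-methoxyphenyl)thiocarbamate (10 mol %, whichever pseudo-enantiomer gives (R)-**5**), CHCl3/PhMe 1:2, −78 °C; then Bu4NBr (10 mol %), 0 °C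
Reagents that add atoms: NBS, O=C1CCC(=O)N1Br (supplies Br)
Why: Proposed new method: catalytic enantioselective vinylogous bromolactonisation of a cross-conjugated trienoic acid, in which the thiocarbamate sulfur activates NBS while the protonated quinuclidine ion-pairs the carboxylate, Br+ is delivered to the proximal diene (at the exocyclic CH2 in a 1,4-mode, or at C3 in a 1,2-mode) and the carboxylate closes a five-membered ring on C4 of the s-trans diene from one enantiotopic face, forming the lactone and setting C6 (R) as the first stereocentre, with both regioisomeric allylic bromides converging on **5** by bromide-mediated SN2′ equilibration; the closest known reactions are cinchona thiocarbamate/urea-catalysed asymmetric bromolactonisations of 1,2-disubstituted alkenoic acids and the 1,4-bromolactonisation of conjugated enynes.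

**Step 3**
Reactants: **6** (E)-4-oxopent-2-enoic acid; **7** N,O-dimethylhydroxylamine hydrochloride
Product: **8** (E)-N-methoxy-N-methyl-4-oxopent-2-enamide
Conditions: EDC·HCl, N-methylmorpholine, CH2Cl2, 0 °C → rt
Reagents that add atoms: N,O-dimethylhydroxylamine hydrochloride, CNOC.Cl
Why: Carbodiimide amide coupling gives the Weinreb amide, masking the acid as a latent ketone so that the methyl ketone is the only carbonyl able to react in step 4.

**Step 4**
Reactants: **8**; **9** diisopropyl allylboronate
Product: **10** (R,E)-4-hydroxy-N-methoxy-N,4-dimethylhepta-2,6-dienamide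
Conditions: (R)-3,3′-Br2-BINOL (15 mol %), **9** (1.5 equiv), PhCF3/PhMe 3:1, −35 °C; aq. work-up
Reagents that add atoms: diisopropyl allylboronate, C=CCB(OC(C)C)OC(C)C (supplies the allyl group)
Why: Chiral-diol-catalysed asymmetric allylboration of a methyl alkenyl ketone: the BINOL-exchanged, more Lewis-acidic boronate adds through a closed chair transition state to the Re face (alkenyl group pseudo-equatorial), setting the tertiary carbinol C10 as R.

**Step 5**
Reactants: **10**; **11** isopropenylmagnesium bromide
Product: **12** (R,E)-6-hydroxy-2,6-dimethylnona-1,4,8-trien-3-one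
Conditions: **11** (3 equiv), THF, −78 → 0 °C; aq. NH4Cl
Reagents that add atoms: isopropenylmagnesium bromide, C=C(C)[Mg]Br
Why: Weinreb ketone synthesis: the chelated tetrahedral intermediate stops at the ketone, and the magnesium alkoxide of the tertiary alcohol is inert, so C10 is untouched.

**Step 6**
Reactants: **12**; **13** ozone
Product: **14** (R,E)-3-hydroxy-3,7-dimethyl-6-oxoocta-4,7-dienal (used crude)
Conditions: O3 (1.0 equiv, Sudan Red 7B end-point), pyridine (3 equiv), CH2Cl2, −78 °C
Reagents that add atoms: ozone, [O-][O+]=O
Why: Chemoselective ozonolysis: electrophilic ozone cleaves the isolated monosubstituted alkene much faster than the two electron-poor enone C=C bonds, and pyridine gives the aldehyde directly without a reductive work-up.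

**Step 7**
Reactants: **5** (1.3 equiv); **14**
Product: **15** (4R,5R)-4-[(1S,3R,4E)-1,3-dihydroxy-3,7-dimethyl-6-oxoocta-4,7-dien-1-yl]-5-ethenyl-3-methylideneoxolan-2-one
Conditions: In powder (1.5 equiv), THF/H2O 3:1, rt
Reagents that add atoms: none
Why: Indium-mediated Barbier 2-(alkoxycarbonyl)allylation: the allylindium from **5** reacts at its γ-carbon (C7) on the face anti to the C6 vinyl group (6,7-trans) through a chair transition state with the aldehyde chain equatorial, which regenerates the exocyclic methylene and gives the 8S carbinol, while the neutral aqueous medium leaves the dienone untouched and avoids translactonisation or oxa-Michael closure.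

**Step 8**
Reactants: **15**; **16** tiglic acid
Product: **17** (1R,3R,4E)-1-[(2R,3R)-2-ethenyl-4-methylidene-5-oxooxolan-3-yl]-3-hydroxy-3,7-dimethyl-6-oxoocta-4,7-dien-1-yl (2E)-2-methylbut-2-enoate
Conditions: PPh3/DIAD (premixed, 2 equiv), **16** (2 equiv), PhMe, 0 °C → rt
Reagents that add atoms: tiglic acid, C/C=C(\C)C(=O)O
Why: Mitsunobu esterification: SN2 displacement of the C8 oxyphosphonium by tiglate inverts 8S to the required 8R and installs the ester in one operation, the tertiary C10–OH being unreactive.

**Step 9**
Reactants: **17**
Product: **18** eupaheliangolide A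
Conditions: Hoveyda–Grubbs II (15 mol %, added in portions), 1,4-benzoquinone (30 mol %), PhMe (1 mM), 90 °C
Reagents that add atoms: none (ethylene is lost)
Why: Ring-closing metathesis between the C5 vinyl group and the isopropenyl ketone: the rigid E-enone and trans-lactone turn the chain so the ten-membered ring closes to the Z-trisubstituted enone of the heliangolide core, with no stereocentre touched.

## Compound list

1 | sorbic acid, (2E,4E)-hexa-2,4-dienoic acid | C/C=C/C=C/C(=O)O | starting material
2 | Eschenmoser's salt | C=[N+](C)C.[I-] | starting material (reagent)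
3 | (3E)-2-methylidenehexa-3,5-dienoic acid | C=C/C=C/C(=C)C(=O)O | intermediate
4 | N-bromosuccinimide | O=C1CCC(=O)N1Br | starting material (reagent)
5 | (5R)-3-(bromomethyl)-5-ethenylfuran-2(5H)-one | O=C1O[C@H](C=C)C=C1CBr | intermediate
6 | (E)-4-oxopent-2-enoic acid | CC(=O)/C=C/C(=O)O | starting material
7 | N,O-dimethylhydroxylamine hydrochloride | CNOC.Cl | starting material (reagent)
8 | (E)-N-methoxy-N-methyl-4-oxopent-2-enamide | CC(=O)/C=C/C(=O)N(C)OC | intermediate
9 | diisopropyl allylboronate | C=CCB(OC(C)C)OC(C)C | starting material (reagent)
10 | (R,E)-4-hydroxy-N-methoxy-N,4-dimethylhepta-2,6-dienamide | C=CC[C@@](C)(O)/C=C/C(=O)N(C)OC | intermediate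
11 | isopropenylmagnesium bromide | C=C(C)[Mg]Br | starting material (reagent)
12 | (R,E)-6-hydroxy-2,6-dimethylnona-1,4,8-trien-3-one | C=CC[C@@](C)(O)/C=C/C(=O)C(C)=C | intermediate
13 | ozone | [O-][O+]=O | starting material (reagent)
14 | (R,E)-3-hydroxy-3,7-dimethyl-6-oxoocta-4,7-dienal | O=CC[C@@](C)(O)/C=C/C(=O)C(C)=C | intermediate
15 | (4R,5R)-4-[(1S,3R,4E)-1,3-dihydroxy-3,7-dimethyl-6-oxoocta-4,7-dien-1-yl]-5-ethenyl-3-methylideneoxolan-2-one | C=C1C(=O)O[C@H](C=C)[C@H]1[C@@H](O)C[C@@](C)(O)/C=C/C(=O)C(C)=C | intermediate
16 | tiglic acid, (2E)-2-methylbut-2-enoic acid | C/C=C(\C)C(=O)O | starting material (reagent)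
17 | (1R,3R,4E)-1-[(2R,3R)-2-ethenyl-4-methylidene-5-oxooxolan-3-yl]-3-hydroxy-3,7-dimethyl-6-oxoocta-4,7-dien-1-yl (2E)-2-methylbut-2-enoate | C=C1C(=O)O[C@H](C=C)[C@H]1[C@H](OC(=O)/C(C)=C/C)C[C@@](C)(O)/C=C/C(=O)C(C)=C | intermediate
18 | eupaheliangolide A, (3aR,4R,6R,7E,10Z,11aR)-6-hydroxy-6,10-dimethyl-3-methylidene-2,9-dioxo-2,3,3a,4,5,6,9,11a-octahydrocyclodeca[b]furan-4-yl (2E)-2-methylbut-2-enoate | C=C1C(=O)O[C@@H]2/C=C(/C)C(=O)/C=C/[C@](C)(O)C[C@@H](OC(=O)/C(C)=C/C)[C@@H]12 | target

## Summary

**Total steps:** 9
**Longest linear sequence:** 7 (steps 3–9, from **6**)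

**Three steps most likely to fail**

1. **Step 2 (proposed new bromolactonisation).** The risks are enantioselectivity, 1,2- versus 1,4-regiochemistry, and Diels–Alder dimerisation of triene acid **3**.
   Fallback (known chemistry): make rac-**5** by acylating penta-1,4-dien-3-ol with 2-(bromomethyl)acryloyl chloride and closing the butenolide by Grubbs II ring-closing metathesis. Couple it with enantiopure **14** and separate the two diastereomeric Barbier adducts by chromatography, so that C10 (from the established allylboration) is the sole source of absolute configuration.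

2. **Step 9 (ring-closing metathesis).** The risks are ten-ring strain and oligomerisation, formation of the 4E isomer, and competing closure onto the C1=C2 enone.
   Fallback: Nozaki–Hiyama–Kishi macrocyclisation at C3–C4. Carry a (Z)-2-iodoprop-1-enyl group on the butenolide in place of vinyl and an (E)-enal at C3 in place of the isopropenyl ketone, close with CrCl2/NiCl2 in DMSO, then oxidise the C3 carbinol with Dess–Martin periodinane. The C4=C5 geometry then comes from the vinyl iodide.

3. **Step 8 (Mitsunobu inversion).** The risks are the hindered secondary carbinol, E2 elimination to a C7=C8 diene, and phosphine addition to the α-methylene lactone.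
   Fallback: obtain the 8R carbinol directly by changing the coupling to an open-transition-state allylation. BF3·OEt2-promoted addition of the tributylstannyl analogue of **5** to the C10-TES ether of **14** is syn-selective; then acylate with tiglic anhydride/DMAP with retention.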